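# Proposed synthesis of (3S)-3-(3-hydroxy-2,4,5-trimethoxyphenyl)-8-methoxychroman-7-ol (31, CNP0201239.1)

## The problem

Compound 31 is an isoflavan. Ring A is fused to a saturated pyran ring (O1, C2, C3, C4, C4a, C8a), and C3 carries the fully substituted ring B. The only stereocentre is C3 (S), and no other centre exists to direct it, so it must be set by an external element. Because C3 lies between C2 and the ring B ipso carbon, any intermediate with a carbonyl group or a cation at C2 makes its hydrogen labile. Six oxygen substituents must be placed without ambiguity: O1, 8-OMe and 7-OH are contiguous on ring A, and ring B has four contiguous oxygens of which only O3', flanked by two methyl ethers, is a free phenol. On a tetraoxygenated benzene ring the two remaining positions are activated almost equally, so C1' of ring B cannot be found by ordinary electrophilic substitution and must be marked in another way. The two phenols are electron-rich and easily oxidised, and as free OH groups they would consume Grignard base and bind Lewis acids, so both are best kept as ethers that fall together in one neutral step at the end. The feature that allows a short, convergent plan is on ring A: the phenolic O1 is ortho to the benzylic C4 methylene, so O1–C8a–C4a–C4 is a latent ortho-quinone methide, and C2–C3 can be added to it as an enol ether that already carries ring B.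

## Retrosynthesis

**Unmasking last (31 ⇒ 30).** The last step cleaves only the two O–benzyl bonds at O7 and O3'. Benzyl is preferred to silyl or acetal groups because it withstands organolithium and Grignard reagents, BF3 and palladium coupling. It is preferred to a further alkyl ether because its removal needs no boron halide, which would not reliably spare the four methyl ethers. Precursor 30 has the complete skeleton and the C3 stereocentre. The forward step must leave the chroman C–O bonds and C3 alone, which neutral hydrogenolysis does.

**C2 as an acetal (30 ⇒ 28).** The C2–H bond is traced back to a C2–O bond to a chiral alkoxy group. This raises C2 to the acetal level, which is what an enol ether delivers in a cycloaddition, and it places the auxiliary on the atom next to C3. A lactone at C2 was the neighbouring choice; it was set aside because an aryl-substituted lactone α-carbon is acidic and C3 would be lost. The forward reaction must ionise the exocyclic C–O bond and transfer hydride to C2 without enolisation towards C3.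

**The key disconnection (28 ⇒ 6 + 24).** Two bonds of the pyran ring are cut together, C3–C4 and O1–C2. This divides 28 into the ortho-quinone methide 27 (ring A with C4) and the Z enol ether 24 (C2, C3, ring B and the auxiliary). Cutting O1–C2 alone (phenol alkylation) or C3–C4 alone (enolate benzylation) would each need a second ring-forming operation and a separate asymmetric step. The paired cut forms the ring and the stereocentre at once and is fully convergent. Compound 27 cannot be stored and is released in the flask from the O-Boc salicyl alcohol 6. The forward reaction must generate 27 cold in the presence of 24, and must add to one face of the enol ether with O1 bonding to the acetal carbon.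

**Ring A (6 ⇒ 5 ⇒ 4 ⇒ 3 ⇒ 1).** Alcohol 6 is related to aldehyde 5 by reduction, 5 to phenol 4 by removal of the carbonate, and 4 to 3 by removal of the O4 benzyl group. The single C–C bond cut is that of the formyl carbon (the later C4) to the ring of 2-methoxyresorcinol 1. Compound 1 already has the three contiguous oxygens, and its two open activated positions are equivalent, so formylation is unambiguous. The two hydroxyls of 3 differ because one is hydrogen-bonded to the aldehyde. Reduction follows carbonate formation and uses borane, so that no metal alkoxide forms next to the carbonate before step 12.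

**The enol ether (24 ⇒ 23 ⇒ 19 + 14; 19 ⇒ 15 + 16).** The Z double bond is traced back to the triple bond of alkynyl ether 23, because syn semihydrogenation gives the Z isomer only; carbonyl olefination with an alkoxymethyl ylide would give isomer mixtures. Compound 23 is cut at the C(sp)–C1' bond into aryl iodide 14 and an alkoxyacetylide made from dichlorovinyl ether 19. Both vinyl carbons come from trichloroethylene 16, and the oxygen with its two stereocentres comes from (1R,2S)-2-phenylcyclohexanol 15. The coupling must run at room temperature because secondary alkyl alkynyl ethers fragment on heating, which is why the iodide is wanted.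

**Ring B (14 ⇒ 13 ⇒ 12 ⇒ 9 ⇒ 7).** The C1'–I bond is traced back to a C1'–Si bond. Ipso substitution puts iodine exactly where silicon was, whereas direct iodination of the silicon-free analogue of 13 would have to choose between two ring positions of nearly equal activation. The O3' benzyl ether goes back to phenol 12, whose C–O bond is cut to a C–H bond lying between two methoxy groups of arylsilane 9, the classic site of directed lithiation. Compound 9 comes from commercial 1-bromo-2,4,5-trimethoxybenzene 7, in which the bromine marks C1'. Four steps thus fix all six ring B positions without relying on subtle electronic differences.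

## Roads not taken

**Alternative 1:** The cut is the C3–C1' bond, made together with a temporary bond from a ring B oxygen to C4.
- Forward step: 7-isopropoxy-8-methoxy-2H-chromene A2 would add through its C3 to 2-methoxy-1,4-benzoquinone A3, activated by the chiral diolate (TADDOLate)TiCl2 of tetravalent titanium, made from TiCl4, Ti(OiPr)4 and the TADDOL diol. The quinone oxygen then closes onto C4 to give the cis-fused pterocarpan A1, whose benzylic C4–O bond is cleaved afterwards by hydrogenolysis.
- Merits: both partners are small and achiral, C3 is set under reagent control in the bond-forming step, and C2 never passes through an acetal or a cation.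
- Weak points: the quinone-derived ring of A1 (the later ring B) has only three oxygens and a hydrogen at the carbon that becomes C3'. After C4–O cleavage the hydroxyls at C2' and C5' must be methylated, and a hydroxyl must still be inserted at C3' between two oxygens on the complete, electron-rich skeleton. The isopropyl ether must then be removed in the presence of five methyl ethers. A quinone carrying the extra oxygen would offer two alkoxy groups to the titanium centre and two directions of attack. The chiral titanium reagent is stoichiometric, and the level of induction in this reaction type varies with the substitution of both partners.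
- Comparison: this road is better in the number of steps to the carbon skeleton and in the safety of C3 after its formation. The chosen plan sets against this that ring B arrives with all four oxygens in place and differentiated, that no oxidation of the assembled skeleton is needed, and that the chiral controller is a recoverable alcohol.

**Alternative 2:** The cut is the C7–C8 bond of ring A.
- Forward step: NaOMe would deprotonate the methoxymethyl ketone carbon of keto ester A5, and the carbanion would attack the ester carbonyl (a Dieckmann-type Claisen condensation). This closes the six-membered carbocycle as the 2-methoxycyclohexane-1,3-dione A4. Dehydrogenation to the resorcinol, desilylation and closure of the primary alcohol onto the neighbouring phenol would follow.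
- Merits: the three contiguous oxygens of ring A are placed by construction, the stereocentre is two carbons from the nearest enolisable position and is not endangered by the base, and only simple carbonyl chemistry is used.
- Weak points: the sequence builds in several steps a ring that is commercially available as 2-methoxyresorcinol 1. A5 has three enolisable positions, so the condensation depends on thermodynamic funnelling to the dione. The aromatisation of A4 is an oxidation that must spare the electron-rich ring B and its benzyl ether. The key step creates neither the stereocentre nor the pyran ring, so both need separate operations, one of them an asymmetric step.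
- Comparison: this road equals the chosen plan in regiochemical certainty for ring A, but not in step economy or convergence. The chosen plan buys ring A and makes ring and stereocentre in one step.

**Alternative 3:** The cuts are the O1–C8a bond and the C8–O bond.
- Forward step: LiN(iPr)2 would convert bromoarene A7 into the C8–C8a aryne, the tethered primary alkoxide would add to C8a and close the pyran ring, and the resulting C8 aryllithium would be trapped with B(OMe)3 and oxidised with H2O2 to the chroman-8-ol A6. Methylation of O8 and removal of the two methoxymethyl groups would finish.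
- Merits: two C–O bonds of ring A arise in one flask, the 8-oxygen is tied to the ring closure and cannot be misplaced, ring A needs only a simple bromoarene, and C2 stays at the ether level, so C3 is never next to a cation.
- Weak points: the aryllithium forms in the presence of diisopropylamine and is likely to be protonated before the borate is added, and the borate cannot be present from the start because the amide base would attack it. The stereocentre of A7 must be made beforehand by a separate asymmetric step, and two further steps follow the key step.
- Comparison: this road is better in avoiding an acetal next to C3. The chosen plan sets against this that the 8-methoxy group is bought with 1, that the stereocentre is created in the ring-forming step, and that every step has precedent in its reaction type.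

Key step: step 12

Assumption: the face of 24 that the phenyl group shields is assigned from the s-trans enol ether conformer with the carbinol C–H eclipsing the vinyl C–O bond; if the sense proved opposite, (1S,2R)-2-phenylcyclohexanol would be used in step 9 with no other change.

## Route

Step 1
Reactants: 1 2-methoxyresorcinol
Product: 3 2,4-dihydroxy-3-methoxybenzaldehyde, via iminium chloride 2 (not isolated)
Conditions: POCl3, DMF, MeCN, 0 °C → rt; then H2O, 50 °C
Reagents that add atoms: N,N-dimethylformamide, CN(C)C=O; water, O
Why: Vilsmeier–Haack formylation; the chloroiminium electrophile attacks the position ortho to one hydroxyl and para to the other (the two such positions are equivalent by symmetry). The iminium group of 2 deactivates the ring against a second attack and is hydrolysed on work-up.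

Step 2
Reactants: 3 2,4-dihydroxy-3-methoxybenzaldehyde
Product: 4 4-(benzyloxy)-2-hydroxy-3-methoxybenzaldehyde
Conditions: BnBr, NaHCO3, MeCN, 80 °C
Reagents that add atoms: benzyl bromide, BrCc1ccccc1
Why: Williamson etherification under weak base; the 4-OH is para to the formyl group and the more acidic hydroxyl, while the 2-OH is held in a hydrogen bond to the carbonyl oxygen. Hydrogencarbonate should therefore alkylate O4 only, as is standard for 2,4-dihydroxybenzaldehydes.

Step 3
Reactants: 4 4-(benzyloxy)-2-hydroxy-3-methoxybenzaldehyde
Product: 5 tert-butyl [3-(benzyloxy)-6-formyl-2-methoxyphenyl] carbonate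
Conditions: Boc2O, DMAP (cat.), i-Pr2NEt, THF, rt
Reagents that add atoms: di-tert-butyl dicarbonate, CC(C)(C)OC(=O)OC(=O)OC(C)(C)C
Why: DMAP-catalysed acylation of the phenol with Boc2O gives the aryl tert-butyl carbonate; no other group in 4 is nucleophilic.

Step 4
Reactants: 5 tert-butyl [3-(benzyloxy)-6-formyl-2-methoxyphenyl] carbonate
Product: 6 tert-butyl [3-(benzyloxy)-6-(hydroxymethyl)-2-methoxyphenyl] carbonate
Conditions: BH3·THF, THF, 0 °C; then H2O
Reagents that add atoms: none
Why: Borane reduction of the aldehyde proceeds without a metal alkoxide, so nothing can pull the carbonate onto the benzylic oxygen before the key step. Aryl carbonate and benzyl ether are inert to BH3 at 0 °C.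

Step 5
Reactants: 7 1-bromo-2,4,5-trimethoxybenzene
Product: 9 trimethyl(2,4,5-trimethoxyphenyl)silane, via aryllithium 8 (not isolated)
Conditions: n-BuLi, THF, −78 °C; then Me3SiCl, −78 °C → rt
Reagents that add atoms: chlorotrimethylsilane, C[Si](C)(C)Cl
Why: Bromine–lithium exchange is faster than any deprotonation at −78 °C, and aryllithium 8 is silylated by Me3SiCl. The silyl group marks C1' and is exchanged for iodine in step 8.

Step 6
Reactants: 9 trimethyl(2,4,5-trimethoxyphenyl)silane
Product: 12 2,3,6-trimethoxy-5-(trimethylsilyl)phenol, via aryllithium 10 (not isolated), via dimethyl arylboronate 11 (not isolated)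
Conditions: n-BuLi, THF, 0 °C → rt; B(OMe)3, −78 °C → rt; then H2O2, aq. NaOH, 0 °C
Reagents that add atoms: hydrogen peroxide, OO
Why: Directed ortho-metalation; the C–H between two methoxy groups is the favoured site through double coordination, whereas the other ring C–H is flanked by the bulky, non-coordinating SiMe3 group. Borylation and oxidative migration of the aryl group from boron to oxygen then give the phenol.

Step 7
Reactants: 12 2,3,6-trimethoxy-5-(trimethylsilyl)phenol
Product: 13 [3-(benzyloxy)-2,4,5-trimethoxyphenyl]trimethylsilane
Conditions: BnBr, K2CO3, DMF, 50 °C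
Reagents that add atoms: benzyl bromide, BrCc1ccccc1
Why: Williamson etherification of the hindered phenol; the arylsilane tolerates carbonate base.

Step 8
Reactants: 13 [3-(benzyloxy)-2,4,5-trimethoxyphenyl]trimethylsilane
Product: 14 3-(benzyloxy)-1-iodo-2,4,5-trimethoxybenzene
Conditions: ICl, CH2Cl2, −78 → 0 °C
Reagents that add atoms: iodine monochloride, ClI
Why: Ipso-iododesilylation; the electrophile attacks the silicon-bearing carbon, which is ortho and para to methoxy groups and stabilised by the β-silicon effect. Iodine therefore takes exactly the place of silicon, and the ring B pattern is fixed.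

Step 9
Reactants: 15 (1R,2S)-2-phenylcyclohexanol; 16 trichloroethylene
Product: 19 (E)-1,2-dichlorovinyl (1R,2S)-2-phenylcyclohexyl ether, via potassium alkoxide 17 (not isolated), via dichloroacetylene 18 (not isolated)
Conditions: KH, THF, rt; then 16 added at −50 °C, warmed to rt
Reagents that add atoms: none
Why: Known preparation of 1,2-dichlorovinyl ethers; base converts 16 into dichloroacetylene 18, to which alkoxide 17 adds in anti fashion to give the E ether. The stereocentres of 15 are not involved.

Step 10
Reactants: 19 (E)-1,2-dichlorovinyl (1R,2S)-2-phenylcyclohexyl ether; 14 3-(benzyloxy)-1-iodo-2,4,5-trimethoxybenzene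
Product: 23 [3-(benzyloxy)-2,4,5-trimethoxyphenyl]ethynyl (1R,2S)-2-phenylcyclohexyl ether, via chloroethynyl ether 20 (not isolated), via lithium acetylide 21 (not isolated), via alkynylzinc chloride 22 (not isolated)
Conditions: n-BuLi (2.2 equiv), THF, −78 → −40 °C; ZnCl2, −40 → 0 °C; then 14, Pd(PPh3)4 (cat.), rt
Reagents that add atoms: none
Why: n-BuLi converts 19 by elimination (20) and chlorine–lithium exchange into acetylide 21, and transmetalation gives alkynylzinc chloride 22. Negishi coupling with the aryl iodide then forms the C(sp)–C1' bond at room temperature, which avoids isolating a terminal alkynyl ether and the heat at which secondary alkyl alkynyl ethers fragment.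

Step 11
Reactants: 23 [3-(benzyloxy)-2,4,5-trimethoxyphenyl]ethynyl (1R,2S)-2-phenylcyclohexyl ether
Product: 24 (Z)-2-[3-(benzyloxy)-2,4,5-trimethoxyphenyl]ethenyl (1R,2S)-2-phenylcyclohexyl ether
Conditions: H2 (1 atm), Pd/CaCO3 poisoned with Pb(OAc)2, quinoline, EtOAc, rt
Reagents that add atoms: none
Why: Lindlar semihydrogenation; syn delivery of hydrogen to the alkyne on the poisoned palladium surface gives the Z enol ether. Quinoline suppresses over-reduction, and benzyl ethers are not cleaved by this catalyst.

Step 12
Reactants: 6 tert-butyl [3-(benzyloxy)-6-(hydroxymethyl)-2-methoxyphenyl] carbonate; 24 (Z)-2-[3-(benzyloxy)-2,4,5-trimethoxyphenyl]ethenyl (1R,2S)-2-phenylcyclohexyl ether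
Product: 28 (2S,3S)-7-(benzyloxy)-3-[3-(benzyloxy)-2,4,5-trimethoxyphenyl]-8-methoxy-2-{[(1R,2S)-2-phenylcyclohexyl]oxy}chromane, via chloromagnesium alkoxide 25 (not isolated), via chloromagnesium phenoxide 26 (not isolated), via ortho-quinone methide 27 (not isolated)
Conditions: t-BuMgCl (slow addition), toluene, −78 °C → rt; 6 in excess over 24
Reagents that add atoms: none
Why: t-BuMgCl deprotonates the benzylic alcohol of 6 to alkoxide 25, the Boc group migrates from the phenolic to the benzylic oxygen to give phenoxide 26, and 26 expels tert-butyl carbonate below room temperature to give ortho-quinone methide 27. Compound 27 is an electron-poor 1-oxadiene and 24 an electron-rich alkene, so they combine in a concerted but asynchronous inverse-electron-demand hetero-Diels–Alder reaction, the known behaviour of ortho-quinone methides generated this way towards enol ethers, chiral ones included. The pyran ring is closed by this [4+2] cycloaddition, C4 bonding to the enol ether β-carbon (C3) and O1 to the α-carbon (C2). This orientation is secured by the frontier orbitals: the largest LUMO coefficient of 27 is on the exocyclic methylene and the largest HOMO coefficient of 24 on the β-carbon, so positive charge builds up on the oxygen-stabilised C2. C3 is controlled by the auxiliary: in the s-trans conformer of the Z enol ether the phenyl group of the trans-2-phenylcyclohexyl residue lies over one face of the double bond, and addition to the open face gives 3S with the (1R,2S) alcohol. C2 is controlled by the suprafacial addition to the Z alkene, which places the auxiliary oxygen cis to ring B (2S); this centre is removed in step 13. Because the methide carbon bears no substituent, endo and exo approach to the same alkene face lead to the same product, so only regioselectivity and facial selectivity are required. The chloromagnesium counter-ion and the two ring A donor groups moderate the reactivity of 27 and disfavour its self-addition, and the product of addition to the other face is a diastereomer of 28 that can be removed by chromatography.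

Step 13
Reactants: 28 (2S,3S)-7-(benzyloxy)-3-[3-(benzyloxy)-2,4,5-trimethoxyphenyl]-8-methoxy-2-{[(1R,2S)-2-phenylcyclohexyl]oxy}chromane
Product: 30 (3S)-7-(benzyloxy)-3-[3-(benzyloxy)-2,4,5-trimethoxyphenyl]-8-methoxychromane, via chromenylium ion 29 (not isolated)
Conditions: Et3SiH, BF3·OEt2, CH2Cl2, −78 → −20 °C; then aq. NaHCO3
Reagents that add atoms: none
Why: Ionic hydrogenation of an acetal; BF3 ionises the exocyclic C2–O bond (the more basic, alkyl-type oxygen) to ion 29, which Et3SiH reduces to the C2 methylene. C3 is not a reacting centre and should keep its configuration as long as hydride capture is faster than loss of the C3 proton, which low temperature and excess silane favour.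

Step 14
Reactants: 30 (3S)-7-(benzyloxy)-3-[3-(benzyloxy)-2,4,5-trimethoxyphenyl]-8-methoxychromane
Product: 31 (3S)-3-(3-hydroxy-2,4,5-trimethoxyphenyl)-8-methoxychroman-7-ol
Conditions: H2 (1 atm), Pd/C, EtOAc/MeOH, rt
Reagents that add atoms: none
Why: Hydrogenolysis of the two benzyl aryl ethers over palladium; the chroman C–O bonds are not benzylic and C3 carries no leaving group, so the stereocentre is untouched.

## Compound list

1 | 2-methoxyresorcinol (2-methoxybenzene-1,3-diol) | COc1c(O)cccc1O | starting material
2 | [(2,4-dihydroxy-3-methoxyphenyl)methylidene]dimethylammonium chloride | C[N+](C)=Cc1ccc(O)c(OC)c1O.[Cl-] | intermediate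
3 | 2,4-dihydroxy-3-methoxybenzaldehyde | O=Cc1ccc(O)c(OC)c1O | intermediate
4 | 4-(benzyloxy)-2-hydroxy-3-methoxybenzaldehyde | O=Cc1ccc(OCc2ccccc2)c(OC)c1O | intermediate
5 | tert-butyl [3-(benzyloxy)-6-formyl-2-methoxyphenyl] carbonate | O=Cc1ccc(OCc2ccccc2)c(OC)c1OC(=O)OC(C)(C)C | intermediate
6 | tert-butyl [3-(benzyloxy)-6-(hydroxymethyl)-2-methoxyphenyl] carbonate | OCc1ccc(OCc2ccccc2)c(OC)c1OC(=O)OC(C)(C)C | intermediate
7 | 1-bromo-2,4,5-trimethoxybenzene | COc1cc(OC)c(OC)cc1Br | starting material
8 | (2,4,5-trimethoxyphenyl)lithium | COc1cc(OC)c(OC)cc1[Li] | intermediate
9 | trimethyl(2,4,5-trimethoxyphenyl)silane | COc1cc(OC)c(OC)cc1[Si](C)(C)C | intermediate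
10 | [2,3,6-trimethoxy-5-(trimethylsilyl)phenyl]lithium | [Li]c1c(OC)c(OC)cc([Si](C)(C)C)c1OC | intermediate
11 | dimethyl [2,3,6-trimethoxy-5-(trimethylsilyl)phenyl]boronate | COB(OC)c1c(OC)c(OC)cc([Si](C)(C)C)c1OC | intermediate
12 | 2,3,6-trimethoxy-5-(trimethylsilyl)phenol | Oc1c(OC)c(OC)cc([Si](C)(C)C)c1OC | intermediate
13 | [3-(benzyloxy)-2,4,5-trimethoxyphenyl]trimethylsilane | COc1c(OCc2ccccc2)c(OC)c(OC)cc1[Si](C)(C)C | intermediate
14 | 3-(benzyloxy)-1-iodo-2,4,5-trimethoxybenzene | COc1c(OCc2ccccc2)c(OC)c(OC)cc1I | intermediate
15 | (1R,2S)-2-phenylcyclohexanol | O[C@@H]1CCCC[C@H]1c1ccccc1 | starting material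
16 | trichloroethylene | ClC=C(Cl)Cl | starting material
17 | potassium (1R,2S)-2-phenylcyclohexanolate | [K+].[O-][C@@H]1CCCC[C@H]1c1ccccc1 | intermediate
18 | dichloroacetylene | ClC#CCl | intermediate
19 | (E)-1,2-dichlorovinyl (1R,2S)-2-phenylcyclohexyl ether | Cl/C=C(/Cl)O[C@@H]1CCCC[C@H]1c1ccccc1 | intermediate
20 | chloroethynyl (1R,2S)-2-phenylcyclohexyl ether | ClC#CO[C@@H]1CCCC[C@H]1c1ccccc1 | intermediate
21 | lithium {[(1R,2S)-2-phenylcyclohexyl]oxy}acetylide | [Li]C#CO[C@@H]1CCCC[C@H]1c1ccccc1 | intermediate
22 | chloro({[(1R,2S)-2-phenylcyclohexyl]oxy}ethynyl)zinc | Cl[Zn]C#CO[C@@H]1CCCC[C@H]1c1ccccc1 | intermediate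
23 | [3-(benzyloxy)-2,4,5-trimethoxyphenyl]ethynyl (1R,2S)-2-phenylcyclohexyl ether | COc1cc(C#CO[C@@H]2CCCC[C@H]2c2ccccc2)c(OC)c(OCc2ccccc2)c1OC | intermediate
24 | (Z)-2-[3-(benzyloxy)-2,4,5-trimethoxyphenyl]ethenyl (1R,2S)-2-phenylcyclohexyl ether | COc1cc(/C=C\O[C@@H]2CCCC[C@H]2c2ccccc2)c(OC)c(OCc2ccccc2)c1OC | intermediate
25 | chloromagnesium {4-(benzyloxy)-2-[(tert-butoxycarbonyl)oxy]-3-methoxyphenyl}methanolate | Cl[Mg]OCc1ccc(OCc2ccccc2)c(OC)c1OC(=O)OC(C)(C)C | intermediate
26 | chloromagnesium 3-(benzyloxy)-6-{[(tert-butoxycarbonyl)oxy]methyl}-2-methoxyphenoxide | Cl[Mg]Oc1c(COC(=O)OC(C)(C)C)ccc(OCc2ccccc2)c1OC | intermediate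
27 | 3-(benzyloxy)-2-methoxy-6-methylidenecyclohexa-2,4-dien-1-one (ortho-quinone methide) | C=C1C=CC(OCc2ccccc2)=C(OC)C1=O | intermediate
28 | (2S,3S)-7-(benzyloxy)-3-[3-(benzyloxy)-2,4,5-trimethoxyphenyl]-8-methoxy-2-{[(1R,2S)-2-phenylcyclohexyl]oxy}chromane (2,3-cis) | COc1cc([C@H]2[C@@H](O[C@@H]4CCCC[C@H]4c4ccccc4)Oc3c(ccc(OCc4ccccc4)c3OC)C2)c(OC)c(OCc2ccccc2)c1OC | intermediate
29 | (3S)-7-(benzyloxy)-3-[3-(benzyloxy)-2,4,5-trimethoxyphenyl]-8-methoxy-3,4-dihydrochromenylium ion | COc1cc([C@H]2C=[O+]c3c(ccc(OCc4ccccc4)c3OC)C2)c(OC)c(OCc2ccccc2)c1OC | intermediate
30 | (3S)-7-(benzyloxy)-3-[3-(benzyloxy)-2,4,5-trimethoxyphenyl]-8-methoxychromane | COc1cc([C@H]2COc3c(ccc(OCc4ccccc4)c3OC)C2)c(OC)c(OCc2ccccc2)c1OC | intermediate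
31 | (3S)-3-(3-hydroxy-2,4,5-trimethoxyphenyl)-8-methoxychroman-7-ol (CNP0201239.1) | COc1cc([C@H]2COc3c(ccc(O)c3OC)C2)c(OC)c(O)c1OC | target

## Step count and risk

Total step count: 14. Longest linear sequence: 9 steps (from 7: steps 5, 6, 7, 8, 10, 11, 12, 13, 14).

**Step 12 (key step).** Two processes are most likely to go wrong. The first is self-addition of methide 27 outrunning the cycloaddition, because 24 is a hindered β-aryl enol ether and the limiting partner. The second is incomplete facial discrimination, because the new stereocentre forms at the β-carbon, one atom further from the auxiliary than the α-carbon. The fallback releases the methide slowly and without an organometallic base. It sets out from 4: reductive amination with Me2NH and NaBH(OAc)3 should give 3-(benzyloxy)-6-[(dimethylamino)methyl]-2-methoxyphenol F1, and MeI should convert it into {[4-(benzyloxy)-2-hydroxy-3-methoxyphenyl]methyl}trimethylammonium iodide F2. Warming F2 with 24 and K2CO3 in MeCN lets the phenoxide expel trimethylamine, so that 27 forms at low stationary concentration in the presence of the enol ether. The route is rejoined at 28.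

**Step 13.** Loss of the C3 proton from ion 29 would give an achiral 4H-chromene whose reprotonation erodes the configuration at C3. Ionisation of the ring O1–C2 bond instead of the exocyclic bond would end in ring-opened material. The fallback sets out from 28: hydrolysis with dilute aqueous acid in THF, where water captures the ion at once, should give (3S)-7-(benzyloxy)-3-[3-(benzyloxy)-2,4,5-trimethoxyphenyl]-8-methoxychroman-2-ol F3. NaBH4 in MeOH at 0 °C should reduce its open-chain aldehyde form to (2S)-3-[4-(benzyloxy)-2-hydroxy-3-methoxyphenyl]-2-[3-(benzyloxy)-2,4,5-trimethoxyphenyl]propan-1-ol F4. Mitsunobu etherification (PPh3, DIAD, THF) then closes the O1–C2 bond, and the route is rejoined at 30.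

**Step 10.** The acetylide may form incompletely or decay in the one-flask sequence, butyl may be transferred from residual butylzinc species, oxidative addition of the electron-rich iodide to zerovalent palladium may be slow, and 23 may hydrate or fragment thermally. The fallback makes the vinyl C–O bond instead of the C(sp)–C1' bond and sets out from 14. Iodine–magnesium exchange with i-PrMgCl·LiCl and quenching with DMF should give 3-(benzyloxy)-2,4,5-trimethoxybenzaldehyde F5. Stork–Zhao olefination with [Ph3PCH2I]I and NaN(SiMe3)2 at −78 °C should give 3-(benzyloxy)-1-[(Z)-2-iodoethenyl]-2,4,5-trimethoxybenzene F6. Copper-catalysed Ullmann-type vinyl etherification of F6 with 15 (CuI, 3,4,7,8-tetramethyl-1,10-phenanthroline, Cs2CO3, toluene, 80 °C) proceeds with retention of the alkene geometry. The route is rejoined at 24, and steps 9 and 11 are then not needed.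

**Step 4.** The carbonate may migrate to the new benzylic oxygen during reduction or work-up, followed by elimination and further reduction or oligomerisation. The fallback reverses the order of the two operations and sets out from 4: NaBH4 in MeOH should give 3-(benzyloxy)-6-(hydroxymethyl)-2-methoxyphenol F7. Boc2O with K2CO3 in aqueous THF at 0 °C then acylates the phenoxide in preference to the neutral primary alcohol, and the route is rejoined at 6.

## Further compounds

F1 | step 12 | 3-(benzyloxy)-6-[(dimethylamino)methyl]-2-methoxyphenol | CN(C)Cc1ccc(OCc2ccccc2)c(OC)c1O
F2 | step 12 | {[4-(benzyloxy)-2-hydroxy-3-methoxyphenyl]methyl}trimethylammonium iodide | C[N+](C)(C)Cc1ccc(OCc2ccccc2)c(OC)c1O.[I-]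
F3 | step 13 | (3S)-7-(benzyloxy)-3-[3-(benzyloxy)-2,4,5-trimethoxyphenyl]-8-methoxychroman-2-ol (mixture of C2 epimers) | COc1cc([C@H]2C(O)Oc3c(ccc(OCc4ccccc4)c3OC)C2)c(OC)c(OCc2ccccc2)c1OC
F4 | step 13 | (2S)-3-[4-(benzyloxy)-2-hydroxy-3-methoxyphenyl]-2-[3-(benzyloxy)-2,4,5-trimethoxyphenyl]propan-1-ol | COc1cc([C@@H](CO)Cc2ccc(OCc3ccccc3)c(OC)c2O)c(OC)c(OCc2ccccc2)c1OC
F5 | step 10 | 3-(benzyloxy)-2,4,5-trimethoxybenzaldehyde | COc1cc(C=O)c(OC)c(OCc2ccccc2)c1OC
F6 | step 10 | 3-(benzyloxy)-1-[(Z)-2-iodoethenyl]-2,4,5-trimethoxybenzene | COc1cc(/C=C\I)c(OC)c(OCc2ccccc2)c1OC
F7 | step 4 | 3-(benzyloxy)-6-(hydroxymethyl)-2-methoxyphenol | OCc1ccc(OCc2ccccc2)c(OC)c1O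
A1 | alternative 1 | cis-8-hydroxy-3-isopropoxy-4,9-dimethoxypterocarpan (C6a configured as C3 of 31) | COc1cc2c(cc1O)[C@H]1COc3c(ccc(OC(C)C)c3OC)[C@H]1O2
A2 | alternative 1 | 7-isopropoxy-8-methoxy-2H-chromene | COc1c(OC(C)C)ccc2C=CCOc12
A3 | alternative 1 | 2-methoxy-1,4-benzoquinone | COC1=CC(=O)C=CC1=O
A4 | alternative 2 | 4-{(2S)-2-[3-(benzyloxy)-2,4,5-trimethoxyphenyl]-3-(tert-butyldimethylsilyloxy)propyl}-2-methoxycyclohexane-1,3-dione | COC1C(=O)CCC(C[C@H](CO[Si](C)(C)C(C)(C)C)c2cc(OC)c(OC)c(OCc3ccccc3)c2OC)C1=O
A5 | alternative 2 | methyl 4-{(2S)-2-[3-(benzyloxy)-2,4,5-trimethoxyphenyl]-3-(tert-butyldimethylsilyloxy)propyl}-6-methoxy-5-oxohexanoate | COCC(=O)C(CCC(=O)OC)C[C@H](CO[Si](C)(C)C(C)(C)C)c1cc(OC)c(OC)c(OCc2ccccc2)c1OC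
A6 | alternative 3 | (3S)-7-(methoxymethoxy)-3-[2,4,5-trimethoxy-3-(methoxymethoxy)phenyl]chroman-8-ol | COc1cc([C@H]2COc3c(ccc(OCOC)c3O)C2)c(OC)c(OCOC)c1OC
A7 | alternative 3 | (2S)-3-[2-bromo-4-(methoxymethoxy)phenyl]-2-[2,4,5-trimethoxy-3-(methoxymethoxy)phenyl]propan-1-ol | COCOc1ccc(C[C@H](CO)c2cc(OC)c(OC)c(OCOC)c2OC)c(Br)c1
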